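## Retrosynthetic overview

1. Target ⇐ its octamethyl ether by global O‑demethylation; the 4‑methoxystyryl arm is attached last, at C‑6 of the lower ring, by C–H borylation/Suzuki coupling.
2. Each trans‑2,3‑diaryl‑2,3‑dihydrobenzofuran ⇐ (S)‑2,2‑diarylacetaldehyde dimethyl acetal + aryl Grignard reagent (acetal arylation, then O–C2 closure by an ortho‑methoxy group with loss of its methyl).
3. Each acetal ⇐ E stilbene (3,5‑dioxygenated aryl–CH=CH–2,6‑dimethoxyphenyl) by a reagent‑controlled enantioselective oxidative 1,2‑aryl shift; this makes the C3–aryl bond and sets C‑3′, then C‑3.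
4. Each stilbene ⇐ sterically directed aryl C–H borylation/Suzuki coupling with an (E)‑2‑chloroethenyl arene; every skeletal carbon comes from resorcinol, 4‑bromophenol and (E)‑1,2‑dichloroethene, the phenols being carried as methyl ethers.
5. Ring order: upper dihydrobenzofuran (benzo ring C) first, lower dihydrobenzofuran (benzo ring E) second.

Locants and ring letters: unprimed = lower dihydrobenzofuran (benzo ring E; ring D = 4‑oxygenated phenyl at C‑2; styryl ring F at C‑6). Primed = upper dihydrobenzofuran (benzo ring C; ring A = 2,4‑dioxygenated phenyl at C‑2′; ring B = 3,5‑dioxygenated phenyl at C‑3′). The target is (2S,3S,2′S,3′S), both rings trans.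

The enantiomer of the lactate‑derived λ3‑iodane that adds iodine to the alkene face leading to the (S)‑acetal is chosen by trial.

## Route

Step 1
Reactants: 1 resorcinol
Product: 2 1,3‑dimethoxybenzene
Conditions: MeI (2.5 equiv), K2CO3, DMF, rt
Reagents that add atoms: iodomethane (CI)
Why: Williamson O‑methylation of both phenols installs the methyl ethers that protect the oxygens until the last step.

Step 2
Reactants: 2 1,3‑dimethoxybenzene; 3 (E)‑1,2‑dichloroethene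
Product: 6 2‑[(E)‑2‑chloroethenyl]‑1,3‑dimethoxybenzene, via aryllithium 4 (not isolated), via arylzinc chloride 5 (not isolated)
Conditions: n‑BuLi, THF, 0 °C to rt; ZnCl2, 0 °C; 3 (5 equiv), Pd(PPh3)4 (3 mol %), 50 °C
Reagents that add atoms: none
Why: Directed ortho‑lithiation occurs between the two methoxy groups, and the derived arylzinc undergoes a stereoretentive Negishi mono‑coupling with excess dichloroethene to give the E chloroalkene.

Step 3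
Reactants: 2 1,3‑dimethoxybenzene; 6 2‑[(E)‑2‑chloroethenyl]‑1,3‑dimethoxybenzene
Product: 8 2‑[(E)‑2‑(3,5‑dimethoxyphenyl)ethenyl]‑1,3‑dimethoxybenzene, via arylboronate 7 (not isolated)
Conditions: [Ir(OMe)(cod)]2 (1.5 mol %), 4,4′‑di‑tert‑butyl‑2,2′‑bipyridine, B2pin2, THF, 80 °C; then 6, Pd(OAc)2 (2 mol %), SPhos, K3PO4, H2O, 70 °C
Reagents that add atoms: none
Why: Sterically controlled Ir‑catalysed C–H borylation hits only C‑5 (the one C–H with no ortho substituent), and the crude boronate undergoes Suzuki–Miyaura coupling with 6 with retention of the E geometry.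

Step 4
Reactants: 8 2‑[(E)‑2‑(3,5‑dimethoxyphenyl)ethenyl]‑1,3‑dimethoxybenzene
Product: 9 2‑[(1S)‑1‑(3,5‑dimethoxyphenyl)‑2,2‑dimethoxyethyl]‑1,3‑dimethoxybenzene
Conditions: the appropriate enantiomer of C2‑symmetric 2,6‑bis[1‑(methoxycarbonyl)ethoxy]phenyl‑λ3‑iodanediyl diacetate (1.2 equiv), BF3·OEt2 (2 equiv), CH2Cl2/MeOH 9:1, −78 to −40 °C
Reagents that add atoms: methanol (CO)
Why: Proposed new method: the chiral aryl‑λ3‑iodane adds face‑selectively to the E alkene so that iodine binds the carbon bearing the 3,5‑dimethoxyphenyl group while methanol caps the 2,6‑dimethoxybenzylic cation, the 2,6‑dimethoxyphenyl group then displaces the aryliodonio group from the back (phenonium ion, stereospecific 1,2‑aryl shift with inversion) and methanol traps the oxocarbenium ion, so the face of iodination fixes the new (S) diarylmethine centre in a configurationally stable acetal; the closest known reactions are the racemic oxidative rearrangement of stilbenes to 2,2‑diarylacetaldehyde dimethyl acetals with PhI(OH)OTs or Tl(NO3)3 in methanol and the enantioselective rearrangement of 1,1‑disubstituted aryl alkenes to α‑aryl ketones with lactate‑based λ3‑iodanes.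

Step 5
Reactants: 2 1,3‑dimethoxybenzene
Product: 10 1‑bromo‑2,4‑dimethoxybenzene
Conditions: NBS, MeCN, 0 °C to rt
Reagents that add atoms: N‑bromosuccinimide (O=C1CCC(=O)N1Br)
Why: Electrophilic aromatic bromination goes para to one methoxy group and ortho to the other, the most activated unhindered position.

Step 6
Reactants: 9 2‑[(1S)‑1‑(3,5‑dimethoxyphenyl)‑2,2‑dimethoxyethyl]‑1,3‑dimethoxybenzene; 10 1‑bromo‑2,4‑dimethoxybenzene
Product: 13 (2S,3S)‑2‑(2,4‑dimethoxyphenyl)‑3‑(3,5‑dimethoxyphenyl)‑4‑methoxy‑2,3‑dihydro‑1‑benzofuran, via Grignard reagent 11 (not isolated), via benzylic methyl ether 12 (not isolated)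
Conditions: 10, Mg, Et2O, reflux; 9, TiCl4 (1.2 equiv), CH2Cl2, −78 °C, then the Grignard solution (1.1 equiv); then TiCl4 (1.5 equiv), −78 to −20 °C
Reagents that add atoms: none
Why: Mukaiyama‑type TiCl4‑promoted substitution of one acetal methoxy group by the aryl Grignard reagent at −78 °C gives ether 12 without touching the diarylmethine centre, and further TiCl4 ionises 12 to a 2,4‑dimethoxybenzyl cation that is captured by the neighbouring ortho‑methoxy oxygen (five‑membered neighbouring‑group participation, chloride removing the O‑methyl group as MeCl); the closure is reversible and gives the thermodynamically favoured 2,3‑trans ring, so the fixed C‑3 centre sets C‑2 as S.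

Step 7
Reactants: 13 (2S,3S)‑2‑(2,4‑dimethoxyphenyl)‑3‑(3,5‑dimethoxyphenyl)‑4‑methoxy‑2,3‑dihydro‑1‑benzofuran; 6 2‑[(E)‑2‑chloroethenyl]‑1,3‑dimethoxybenzene
Product: 15 (2S,3S)‑2‑(2,4‑dimethoxyphenyl)‑6‑[(E)‑2‑(2,6‑dimethoxyphenyl)ethenyl]‑3‑(3,5‑dimethoxyphenyl)‑4‑methoxy‑2,3‑dihydro‑1‑benzofuran, via arylboronate 14 (not isolated)
Conditions: [Ir(OMe)(cod)]2 (3 mol %), 3,4,7,8‑tetramethyl‑1,10‑phenanthroline, B2pin2, THF, 80 °C; then 6, Pd(OAc)2 (3 mol %), SPhos, K3PO4, H2O, 70 °C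
Reagents that add atoms: none
Why: C–H borylation selects C‑6 of ring C, the only aromatic C–H in 13 without an ortho substituent, and Suzuki–Miyaura coupling with a second portion of 6 gives the E stilbene without touching the two stereocentres.

Step 8
Reactants: 15 (2S,3S)‑2‑(2,4‑dimethoxyphenyl)‑6‑[(E)‑2‑(2,6‑dimethoxyphenyl)ethenyl]‑3‑(3,5‑dimethoxyphenyl)‑4‑methoxy‑2,3‑dihydro‑1‑benzofuran
Product: 16 (2S,3S)‑6‑[(1S)‑1‑(2,6‑dimethoxyphenyl)‑2,2‑dimethoxyethyl]‑2‑(2,4‑dimethoxyphenyl)‑3‑(3,5‑dimethoxyphenyl)‑4‑methoxy‑2,3‑dihydro‑1‑benzofuran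
Conditions: the appropriate enantiomer of C2‑symmetric 2,6‑bis[1‑(methoxycarbonyl)ethoxy]phenyl‑λ3‑iodanediyl diacetate (1.2 equiv), BF3·OEt2 (2 equiv), CH2Cl2/MeOH 9:1, −78 °C
Reagents that add atoms: methanol (CO)
Why: Proposed new method: the same reagent‑controlled oxidative 1,2‑aryl shift as in step 4 acts on an alkene of the same electronic type (meta‑dioxygenated aryl on one carbon, 2,6‑dimethoxyphenyl on the other), so face‑selective iodination followed by invertive phenonium migration and methanol capture sets the new diarylmethine centre as S under reagent control, while −78 °C and methanol‑buffered BF3 spare the acid‑sensitive 2‑(2,4‑dimethoxyphenyl) ring; the closest known reactions are the racemic PhI(OH)OTs or Tl(NO3)3 rearrangement of stilbenes and the lactate‑iodane rearrangement of 1,1‑disubstituted aryl alkenes.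

Step 9
Reactants: 17 4‑bromophenol
Product: 18 1‑bromo‑4‑methoxybenzene
Conditions: MeI (1.3 equiv), K2CO3, acetone, reflux
Reagents that add atoms: iodomethane (CI)
Why: Williamson O‑methylation protects the phenol as the methyl ether that is needed for the organometallic steps.

Step 10
Reactants: 16 (2S,3S)‑6‑[(1S)‑1‑(2,6‑dimethoxyphenyl)‑2,2‑dimethoxyethyl]‑2‑(2,4‑dimethoxyphenyl)‑3‑(3,5‑dimethoxyphenyl)‑4‑methoxy‑2,3‑dihydro‑1‑benzofuran; 18 1‑bromo‑4‑methoxybenzene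
Product: 21 (2S,3S)‑3‑[(2S,3S)‑2‑(2,4‑dimethoxyphenyl)‑3‑(3,5‑dimethoxyphenyl)‑4‑methoxy‑2,3‑dihydro‑1‑benzofuran‑6‑yl]‑4‑methoxy‑2‑(4‑methoxyphenyl)‑2,3‑dihydro‑1‑benzofuran, via Grignard reagent 19 (not isolated), via benzylic methyl ether 20 (not isolated)
Conditions: 18, Mg, Et2O, reflux; 16, TiCl4 (1.2 equiv), CH2Cl2, −78 °C, then the Grignard solution (1.1 equiv); then TiCl4 (1.5 equiv), −78 to −10 °C
Reagents that add atoms: none
Why: The same Mukaiyama‑type acetal arylation and neighbouring‑group (ortho‑methoxy) cyclisation as in step 6 now proceeds through a 4‑methoxybenzyl cation, and any reversible opening of either benzylic C–O bond recloses to the trans ring without involving C‑3 or C‑3′, so the fixed C‑3 centre sets C‑2 as S.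

Step 11
Reactants: 18 1‑bromo‑4‑methoxybenzene; 3 (E)‑1,2‑dichloroethene
Product: 24 1‑[(E)‑2‑chloroethenyl]‑4‑methoxybenzene, via aryllithium 22 (not isolated), via arylzinc chloride 23 (not isolated)
Conditions: n‑BuLi, THF, −78 °C; ZnCl2, −78 °C to rt; 3 (5 equiv), Pd(PPh3)4 (3 mol %), rt to 40 °C
Reagents that add atoms: none
Why: Bromine–lithium exchange and transmetalation to zinc give an arylzinc chloride whose Negishi mono‑coupling with excess (E)‑1,2‑dichloroethene keeps the E geometry, because oxidative addition of zerovalent palladium into the vinyl C–Cl bond is stereoretentive.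

Step 12
Reactants: 21 (2S,3S)‑3‑[(2S,3S)‑2‑(2,4‑dimethoxyphenyl)‑3‑(3,5‑dimethoxyphenyl)‑4‑methoxy‑2,3‑dihydro‑1‑benzofuran‑6‑yl]‑4‑methoxy‑2‑(4‑methoxyphenyl)‑2,3‑dihydro‑1‑benzofuran; 24 1‑[(E)‑2‑chloroethenyl]‑4‑methoxybenzene
Product: 26 (2S,3S)‑3‑[(2S,3S)‑2‑(2,4‑dimethoxyphenyl)‑3‑(3,5‑dimethoxyphenyl)‑4‑methoxy‑2,3‑dihydro‑1‑benzofuran‑6‑yl]‑4‑methoxy‑2‑(4‑methoxyphenyl)‑6‑[(E)‑2‑(4‑methoxyphenyl)ethenyl]‑2,3‑dihydro‑1‑benzofuran, via arylboronate 25 (not isolated)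
Conditions: [Ir(OMe)(cod)]2 (3 mol %), 3,4,7,8‑tetramethyl‑1,10‑phenanthroline, B2pin2, THF, 80 °C; then 24, Pd(OAc)2 (3 mol %), SPhos, K3PO4, H2O, 70 °C
Reagents that add atoms: none
Why: C–H borylation selects C‑6 of ring E, the only remaining aromatic C–H flanked by two hydrogens, and Suzuki–Miyaura coupling with 24 installs the E styryl arm.

Step 13
Reactants: 26 (2S,3S)‑3‑[(2S,3S)‑2‑(2,4‑dimethoxyphenyl)‑3‑(3,5‑dimethoxyphenyl)‑4‑methoxy‑2,3‑dihydro‑1‑benzofuran‑6‑yl]‑4‑methoxy‑2‑(4‑methoxyphenyl)‑6‑[(E)‑2‑(4‑methoxyphenyl)ethenyl]‑2,3‑dihydro‑1‑benzofuran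
Product: 27 (2S,3S)‑3‑[(2S,3S)‑2‑(2,4‑dihydroxyphenyl)‑3‑(3,5‑dihydroxyphenyl)‑4‑hydroxy‑2,3‑dihydro‑1‑benzofuran‑6‑yl]‑2‑(4‑hydroxyphenyl)‑6‑[(E)‑2‑(4‑hydroxyphenyl)ethenyl]‑2,3‑dihydro‑1‑benzofuran‑4‑ol
Conditions: BBr3 (20 equiv), CH2Cl2, −78 °C to rt; then H2O
Reagents that add atoms: none
Why: BBr3 cleaves all eight aryl methyl ethers (Lewis‑acid ether cleavage), and because the E stilbene and the trans rings are the thermodynamic forms, any reversible opening of a benzylic C–O bond recloses trans without involving C‑3 or C‑3′.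

## Compound list

1 | resorcinol (benzene‑1,3‑diol) | Oc1cccc(O)c1 | starting material
2 | 1,3‑dimethoxybenzene | COc1cccc(OC)c1 | intermediate
3 | (E)‑1,2‑dichloroethene | Cl/C=C/Cl | starting material
4 | (2,6‑dimethoxyphenyl)lithium | [Li]c1c(OC)cccc1OC | intermediate
5 | chloro(2,6‑dimethoxyphenyl)zinc | Cl[Zn]c1c(OC)cccc1OC | intermediate
6 | 2‑[(E)‑2‑chloroethenyl]‑1,3‑dimethoxybenzene | COc1cccc(OC)c1/C=C/Cl | intermediate
7 | 2‑(3,5‑dimethoxyphenyl)‑4,4,5,5‑tetramethyl‑1,3,2‑dioxaborolane | COc1cc(OC)cc(c1)B1OC(C)(C)C(C)(C)O1 | intermediate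
8 | 2‑[(E)‑2‑(3,5‑dimethoxyphenyl)ethenyl]‑1,3‑dimethoxybenzene | COc1cc(OC)cc(/C=C/c2c(OC)cccc2OC)c1 | intermediate
9 | 2‑[(1S)‑1‑(3,5‑dimethoxyphenyl)‑2,2‑dimethoxyethyl]‑1,3‑dimethoxybenzene | COC(OC)[C@@H](c1cc(OC)cc(OC)c1)c1c(OC)cccc1OC | intermediate
10 | 1‑bromo‑2,4‑dimethoxybenzene | COc1ccc(Br)c(OC)c1 | intermediate
11 | bromo(2,4‑dimethoxyphenyl)magnesium | COc1ccc([Mg]Br)c(OC)c1 | intermediate
12 | 2‑[(1S)‑1‑(3,5‑dimethoxyphenyl)‑2‑(2,4‑dimethoxyphenyl)‑2‑methoxyethyl]‑1,3‑dimethoxybenzene (both C‑2 epimers) | COC(c1ccc(OC)cc1OC)[C@@H](c1cc(OC)cc(OC)c1)c1c(OC)cccc1OC | intermediate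
13 | (2S,3S)‑2‑(2,4‑dimethoxyphenyl)‑3‑(3,5‑dimethoxyphenyl)‑4‑methoxy‑2,3‑dihydro‑1‑benzofuran | c1cc(OC)c2c(c1)O[C@H](c1ccc(OC)cc1OC)[C@H]2c1cc(OC)cc(OC)c1 | intermediate
14 | 2‑[(2S,3S)‑2‑(2,4‑dimethoxyphenyl)‑3‑(3,5‑dimethoxyphenyl)‑4‑methoxy‑2,3‑dihydro‑1‑benzofuran‑6‑yl]‑4,4,5,5‑tetramethyl‑1,3,2‑dioxaborolane | CC1(C)OB(OC1(C)C)c1cc(OC)c2c(c1)O[C@H](c1ccc(OC)cc1OC)[C@H]2c1cc(OC)cc(OC)c1 | intermediate
15 | (2S,3S)‑2‑(2,4‑dimethoxyphenyl)‑6‑[(E)‑2‑(2,6‑dimethoxyphenyl)ethenyl]‑3‑(3,5‑dimethoxyphenyl)‑4‑methoxy‑2,3‑dihydro‑1‑benzofuran | COc1cccc(OC)c1/C=C/c1cc(OC)c2c(c1)O[C@H](c1ccc(OC)cc1OC)[C@H]2c1cc(OC)cc(OC)c1 | intermediate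
16 | (2S,3S)‑6‑[(1S)‑1‑(2,6‑dimethoxyphenyl)‑2,2‑dimethoxyethyl]‑2‑(2,4‑dimethoxyphenyl)‑3‑(3,5‑dimethoxyphenyl)‑4‑methoxy‑2,3‑dihydro‑1‑benzofuran | COC(OC)[C@H](c1c(OC)cccc1OC)c1cc(OC)c2c(c1)O[C@H](c1ccc(OC)cc1OC)[C@H]2c1cc(OC)cc(OC)c1 | intermediate
17 | 4‑bromophenol | Oc1ccc(Br)cc1 | starting material
18 | 1‑bromo‑4‑methoxybenzene | COc1ccc(Br)cc1 | intermediate
19 | bromo(4‑methoxyphenyl)magnesium | COc1ccc([Mg]Br)cc1 | intermediate
20 | (2S,3S)‑6‑[(1S)‑1‑(2,6‑dimethoxyphenyl)‑2‑methoxy‑2‑(4‑methoxyphenyl)ethyl]‑2‑(2,4‑dimethoxyphenyl)‑3‑(3,5‑dimethoxyphenyl)‑4‑methoxy‑2,3‑dihydro‑1‑benzofuran (both epimers at the ether carbon) | COC(c1ccc(OC)cc1)[C@H](c1c(OC)cccc1OC)c1cc(OC)c2c(c1)O[C@H](c1ccc(OC)cc1OC)[C@H]2c1cc(OC)cc(OC)c1 | intermediate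
21 | (2S,3S)‑3‑[(2S,3S)‑2‑(2,4‑dimethoxyphenyl)‑3‑(3,5‑dimethoxyphenyl)‑4‑methoxy‑2,3‑dihydro‑1‑benzofuran‑6‑yl]‑4‑methoxy‑2‑(4‑methoxyphenyl)‑2,3‑dihydro‑1‑benzofuran | c1cc(OC)c2c(c1)O[C@H](c1ccc(OC)cc1)[C@H]2c1cc(OC)c2c(c1)O[C@H](c1ccc(OC)cc1OC)[C@H]2c1cc(OC)cc(OC)c1 | intermediate
22 | (4‑methoxyphenyl)lithium | [Li]c1ccc(OC)cc1 | intermediate
23 | chloro(4‑methoxyphenyl)zinc | Cl[Zn]c1ccc(OC)cc1 | intermediate
24 | 1‑[(E)‑2‑chloroethenyl]‑4‑methoxybenzene | COc1ccc(/C=C/Cl)cc1 | intermediate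
25 | 2‑{(2S,3S)‑3‑[(2S,3S)‑2‑(2,4‑dimethoxyphenyl)‑3‑(3,5‑dimethoxyphenyl)‑4‑methoxy‑2,3‑dihydro‑1‑benzofuran‑6‑yl]‑4‑methoxy‑2‑(4‑methoxyphenyl)‑2,3‑dihydro‑1‑benzofuran‑6‑yl}‑4,4,5,5‑tetramethyl‑1,3,2‑dioxaborolane | CC1(C)OB(OC1(C)C)c1cc(OC)c2c(c1)O[C@H](c1ccc(OC)cc1)[C@H]2c1cc(OC)c2c(c1)O[C@H](c1ccc(OC)cc1OC)[C@H]2c1cc(OC)cc(OC)c1 | intermediate
26 | (2S,3S)‑3‑[(2S,3S)‑2‑(2,4‑dimethoxyphenyl)‑3‑(3,5‑dimethoxyphenyl)‑4‑methoxy‑2,3‑dihydro‑1‑benzofuran‑6‑yl]‑4‑methoxy‑2‑(4‑methoxyphenyl)‑6‑[(E)‑2‑(4‑methoxyphenyl)ethenyl]‑2,3‑dihydro‑1‑benzofuran | COc1ccc(/C=C/c2cc(OC)c3c(c2)O[C@H](c2ccc(OC)cc2)[C@H]3c2cc(OC)c3c(c2)O[C@H](c2ccc(OC)cc2OC)[C@H]3c2cc(OC)cc(OC)c2)cc1 | intermediate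
27 | (2S,3S)‑3‑[(2S,3S)‑2‑(2,4‑dihydroxyphenyl)‑3‑(3,5‑dihydroxyphenyl)‑4‑hydroxy‑2,3‑dihydro‑1‑benzofuran‑6‑yl]‑2‑(4‑hydroxyphenyl)‑6‑[(E)‑2‑(4‑hydroxyphenyl)ethenyl]‑2,3‑dihydro‑1‑benzofuran‑4‑ol (CNP0118407.1) | Oc1ccc(/C=C/c2cc(O)c3c(c2)O[C@H](c2ccc(O)cc2)[C@H]3c2cc(O)c3c(c2)O[C@H](c2ccc(O)cc2O)[C@H]3c2cc(O)cc(O)c2)cc1 | target

## Step count and risks

Total step count: 13. Longest linear sequence: 10 steps (1 → 2 → 3 → 4 → 6 → 7 → 8 → 10 → 12 → 13); steps 5, 9 and 11 make side components.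

The three steps most likely to fail:

**Step 4 (proposed new method).** The risks are modest enantioselectivity on an internal 1,2‑diaryl alkene and diversion by attack of an ortho‑methoxy oxygen on the iodonio carbon. The fallback uses known chemistry, sets out from 8 and comes back at 13. Compound 8 is rearranged with achiral PhI(OH)OTs in MeOH at rt (the known racemic oxidative 1,2‑aryl shift of stilbenes). This gives 9 as the racemate, that is together with 2‑[(1R)‑1‑(3,5‑dimethoxyphenyl)‑2,2‑dimethoxyethyl]‑1,3‑dimethoxybenzene F1. The racemate is taken through the conditions of step 6, passing through 12 and its mirror‑image series, 2‑[(1R)‑1‑(3,5‑dimethoxyphenyl)‑2‑(2,4‑dimethoxyphenyl)‑2‑methoxyethyl]‑1,3‑dimethoxybenzene F2 (not isolated). The resulting racemic trans product is 13 plus (2R,3R)‑2‑(2,4‑dimethoxyphenyl)‑3‑(3,5‑dimethoxyphenyl)‑4‑methoxy‑2,3‑dihydro‑1‑benzofuran F3. Preparative chiral SFC on a polysaccharide phase separates the two, and 13 goes on to step 7.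

**Step 8 (the same new method on the advanced substrate).** Added risks are the acid‑sensitive 2‑(2,4‑dimethoxyphenyl) ring and competing oxidation of the many electron‑rich arenes. The fallback uses known chemistry, sets out from 15 and comes back at 21. Compound 15 is rearranged with PhI(OH)OTs in MeOH at 0 °C without stereocontrol. This gives 16 and about as much of its epimer (2S,3S)‑6‑[(1R)‑1‑(2,6‑dimethoxyphenyl)‑2,2‑dimethoxyethyl]‑2‑(2,4‑dimethoxyphenyl)‑3‑(3,5‑dimethoxyphenyl)‑4‑methoxy‑2,3‑dihydro‑1‑benzofuran F4. The mixture is carried through the conditions of step 10, via 20 and the epimeric (2S,3S)‑6‑[(1R)‑1‑(2,6‑dimethoxyphenyl)‑2‑methoxy‑2‑(4‑methoxyphenyl)ethyl]‑2‑(2,4‑dimethoxyphenyl)‑3‑(3,5‑dimethoxyphenyl)‑4‑methoxy‑2,3‑dihydro‑1‑benzofuran F5 (not isolated). The products are 21 and its diastereomer (2R,3R)‑3‑[(2S,3S)‑2‑(2,4‑dimethoxyphenyl)‑3‑(3,5‑dimethoxyphenyl)‑4‑methoxy‑2,3‑dihydro‑1‑benzofuran‑6‑yl]‑4‑methoxy‑2‑(4‑methoxyphenyl)‑2,3‑dihydro‑1‑benzofuran F6. Being diastereomers, they are separated on silica gel or by achiral HPLC, and 21 goes on to step 12.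

**Step 10 (one‑pot arylation and ring closure).** Ionising the 4‑methoxybenzylic methyl ether needs conditions that can also open the more labile upper ring, and surplus aryl metal could arylate the benzylic cation. The fallback sets out from 16 and comes back at 21; it closes the ring first and adds the aryl group second, so only acetal‑level ionisations are needed. Compound 16 with TMSOTf (10 mol %) in CH2Cl2 at −78 °C undergoes ortho‑methoxy‑assisted transacetalisation to the cyclic methyl acetal (3S)‑3‑[(2S,3S)‑2‑(2,4‑dimethoxyphenyl)‑3‑(3,5‑dimethoxyphenyl)‑4‑methoxy‑2,3‑dihydro‑1‑benzofuran‑6‑yl]‑2,4‑dimethoxy‑2,3‑dihydro‑1‑benzofuran F7 (both C‑2 epimers). F7 is then treated with TiCl4 and 19 at −78 °C (C‑arylation of a cyclic acetal, as in C‑glycoside synthesis). The aryl group adds to the five‑membered oxocarbenium ion anti to the C‑3 substituent and gives trans‑21 directly.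

Further compounds

F1 | step 4 | 2‑[(1R)‑1‑(3,5‑dimethoxyphenyl)‑2,2‑dimethoxyethyl]‑1,3‑dimethoxybenzene | COC(OC)[C@H](c1cc(OC)cc(OC)c1)c1c(OC)cccc1OC
F2 | step 4 | 2‑[(1R)‑1‑(3,5‑dimethoxyphenyl)‑2‑(2,4‑dimethoxyphenyl)‑2‑methoxyethyl]‑1,3‑dimethoxybenzene (both C‑2 epimers) | COC(c1ccc(OC)cc1OC)[C@H](c1cc(OC)cc(OC)c1)c1c(OC)cccc1OC
F3 | step 4 | (2R,3R)‑2‑(2,4‑dimethoxyphenyl)‑3‑(3,5‑dimethoxyphenyl)‑4‑methoxy‑2,3‑dihydro‑1‑benzofuran | c1cc(OC)c2c(c1)O[C@@H](c1ccc(OC)cc1OC)[C@@H]2c1cc(OC)cc(OC)c1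
F4 | step 8 | (2S,3S)‑6‑[(1R)‑1‑(2,6‑dimethoxyphenyl)‑2,2‑dimethoxyethyl]‑2‑(2,4‑dimethoxyphenyl)‑3‑(3,5‑dimethoxyphenyl)‑4‑methoxy‑2,3‑dihydro‑1‑benzofuran | COC(OC)[C@@H](c1c(OC)cccc1OC)c1cc(OC)c2c(c1)O[C@H](c1ccc(OC)cc1OC)[C@H]2c1cc(OC)cc(OC)c1
F5 | step 8 | (2S,3S)‑6‑[(1R)‑1‑(2,6‑dimethoxyphenyl)‑2‑methoxy‑2‑(4‑methoxyphenyl)ethyl]‑2‑(2,4‑dimethoxyphenyl)‑3‑(3,5‑dimethoxyphenyl)‑4‑methoxy‑2,3‑dihydro‑1‑benzofuran (both epimers at the ether carbon) | COC(c1ccc(OC)cc1)[C@@H](c1c(OC)cccc1OC)c1cc(OC)c2c(c1)O[C@H](c1ccc(OC)cc1OC)[C@H]2c1cc(OC)cc(OC)c1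
F6 | step 8 | (2R,3R)‑3‑[(2S,3S)‑2‑(2,4‑dimethoxyphenyl)‑3‑(3,5‑dimethoxyphenyl)‑4‑methoxy‑2,3‑dihydro‑1‑benzofuran‑6‑yl]‑4‑methoxy‑2‑(4‑methoxyphenyl)‑2,3‑dihydro‑1‑benzofuran | c1cc(OC)c2c(c1)O[C@@H](c1ccc(OC)cc1)[C@@H]2c1cc(OC)c2c(c1)O[C@H](c1ccc(OC)cc1OC)[C@H]2c1cc(OC)cc(OC)c1
F7 | step 10 | (3S)‑3‑[(2S,3S)‑2‑(2,4‑dimethoxyphenyl)‑3‑(3,5‑dimethoxyphenyl)‑4‑methoxy‑2,3‑dihydro‑1‑benzofuran‑6‑yl]‑2,4‑dimethoxy‑2,3‑dihydro‑1‑benzofuran (both C‑2 epimers) | c1cc(OC)c2c(c1)OC(OC)[C@H]2c1cc(OC)c2c(c1)O[C@H](c1ccc(OC)cc1OC)[C@H]2c1cc(OC)cc(OC)c1
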